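The methylene bridge is cut into a ring A Mannich base and a C-nucleophilic ring B, and ring A itself rests on one aryne event. Ring A carries a vicinal pair, the C2 methyl and the C1 butyryl, directly beside the C6 oxygen of a 2-methylresorcinol core. An aryne spanning C1–C2, with that oxygen as its neighbour, takes up both groups in one flask. Methyl enters at the remote C2 and acyl at C1, so two C–C bonds form under regiocontrol from the C6 methoxyl. The precursor is monobrominated 2,6-dimethoxytoluene (Br at C1, H at C2), combined with MeMgBr and the butyric Weinreb amide. Chelation-guided demethylation then tells the two ethers apart.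

Key step: step 3

Remark: ring A is numbered C1 (butyryl), C2 (CH3), C3 (bridge CH2), C4 (OCH3), C5 (CH3), C6 (OH), and this numbering is used for all ring A precursors. The target has no stereocentre, so no stereocontrol is needed.

Step 1
Reactants: 1 2,6-dimethoxytoluene
Product: 2 1-bromo-2,4-dimethoxy-3-methylbenzene
Conditions: NBS (1.0 equiv), MeCN, 0 °C to rt, dark
Reagents that add atoms: N-bromosuccinimide, O=C1CCC(=O)N1Br
Why: Electrophilic aromatic bromination goes to one of the two equivalent positions that lie ortho to one methoxyl and para to the other, and one equivalent of NBS in polar MeCN without light should stop at the monobromide and spare the benzylic methyl.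

Step 2
Reactants: 3 butyryl chloride
Product: 4 N-methoxy-N-methylbutanamide
Conditions: MeNH(OMe)·HCl (1.05 equiv), K2CO3 (2.2 equiv), CH2Cl2/H2O, 0 °C to rt
Reagents that add atoms: N,O-dimethylhydroxylamine hydrochloride, CNOC.Cl
Why: In this Schotten–Baumann acylation the hydroxylamine freed by K2CO3 is acylated at nitrogen much faster than the acid chloride hydrolyses in the two-phase mixture, and the amide does not react further.

Step 3
Reactants: 2 1-bromo-2,4-dimethoxy-3-methylbenzene; 5 methylmagnesium bromide; 4 N-methoxy-N-methylbutanamide
Product: 11 1-(2,4-dimethoxy-3,6-dimethylphenyl)butan-1-one, via 2-bromoaryllithium 6 (not isolated), via 2-bromoaryl(methyl)magnesium 7 (not isolated), via aryne 8 (not isolated), via arylmagnesium bromide 9 (not isolated), via magnesium hemiaminal chelate 10 (not isolated)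
Conditions: lithium 2,2,6,6-tetramethylpiperidide (LiTMP, 1.3 equiv; from 2,2,6,6-tetramethylpiperidine (TMPH) + n-BuLi, THF, 0 °C) added slowly to 2 + MeMgBr (3 equiv), THF, −78 °C; then to 45 °C; 4 (3.5 equiv), 0 °C to rt; 1 M HCl
Reagents that add atoms: none
Why: LiTMP, too bulky to add readily to an aryne, removes H2, the only hydrogen next to bromine and the most acidic one on the ring (H3 has only one ortho methoxyl, which a non-coordinating amide exploits poorly); since such hindered lithium amides metalate arenes at −78 °C even when magnesium species are present, 6 should form, pass its aryl group to magnesium to give 7, and 7 should expel bromide only on warming, so that aryne 8 is released into a solution already rich in MeMgBr. MeMgBr adds across the strained C1–C2 triple bond (carbomagnesiation), making the C2–CH3 bond and arylmagnesium 9, and 9 attacks Weinreb amide 4 to make the C1–C(=O) bond as chelate 10, which lasts until the acid quench, so that neither 9 nor surplus MeMgBr can add a second time and the surplus only consumes extra amide. The closest known reaction type is the one-pot three-component coupling in which a 3-alkoxyaryne, made from a haloanisole and a lithium base, takes up a Grignard reagent and the resulting ortho-alkoxy arylmagnesium is quenched by a carbonyl electrophile. The selectivity needed is the regiochemistry of addition, and the C6 methoxyl next to C1 secures it: its inductive pull distorts the aryne so that the nucleophile enters at the remote C2 and the carbanion develops at C1 beside oxygen, the C5 methyl presses that methoxyl toward C1 and shields it further, and the C4 methoxyl is too distant to oppose this. Chemoselectivity rests on the inertness of the aryl bromide toward MeMgBr without a catalyst and on adding 4 only after the aryne has been consumed. No ring is closed and no stereocentre remains in 11 (the carbinolamine carbon of 10 is transient and racemic).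

Step 4
Reactants: 11 1-(2,4-dimethoxy-3,6-dimethylphenyl)butan-1-one
Product: 13 1-(2-hydroxy-4-methoxy-3,6-dimethylphenyl)butan-1-one, via aryloxydichloroborane chelate 12 (not isolated)
Conditions: BCl3 (1.2 equiv, 1 M in CH2Cl2), CH2Cl2, −78 °C to 0 °C; then H2O
Reagents that add atoms: none
Why: In this chelation-controlled ether cleavage BCl3 binds the ketone oxygen and reaches only the C6 methoxyl through a six-membered chelate, chloride removes that methyl to give 12, the remote C4 methoxyl stays intact at low temperature, and water frees the hydrogen-bonded phenol.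

Step 5
Reactants: 13 1-(2-hydroxy-4-methoxy-3,6-dimethylphenyl)butan-1-one
Product: 14 1-{3-[(dimethylamino)methyl]-6-hydroxy-4-methoxy-2,5-dimethylphenyl}butan-1-one
Conditions: 37% aq. HCHO (2 equiv), 40% aq. Me2NH (2.5 equiv), EtOH, sealed tube, 80 °C
Reagents that add atoms: formaldehyde, C=O; dimethylamine, CNC
Why: In this phenol Mannich reaction both positions ortho to the C6 hydroxyl (C1 and C5) are occupied, so the iminium ion can enter only at C3, the single ring C–H, which is para to the hydroxyl and ortho to the methoxyl, while under free-amine conditions the hindered, chelated ketone should enolise too slowly to compete.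

Step 6
Reactants: 15 2,4,6-trihydroxytoluene; 3 butyryl chloride
Product: 16 1-(2,4,6-trihydroxy-3-methylphenyl)butan-1-one
Conditions: AlCl3 (3.5 equiv), CH2Cl2/PhNO2, 0 °C to 45 °C; ice/1 M HCl
Reagents that add atoms: none
Why: In this Friedel–Crafts acylation the two free ring carbons of 15 are equivalent, so only one C-acyl isomer can form, any aryl ester is carried on by Fries rearrangement under AlCl3, and the first acyl group deactivates the ring toward a second.

Step 7
Reactants: 14 1-{3-[(dimethylamino)methyl]-6-hydroxy-4-methoxy-2,5-dimethylphenyl}butan-1-one; 16 1-(2,4,6-trihydroxy-3-methylphenyl)butan-1-one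
Product: 18 1-{3-[(3-butanoyl-2,4,6-trihydroxy-5-methylphenyl)methyl]-6-hydroxy-4-methoxy-2,5-dimethylphenyl}butan-1-one, via para-quinone methide 17 (not isolated)
Conditions: 16 (1.1 equiv), 1,4-dioxane, reflux, slow N2 stream
Reagents that add atoms: none
Why: In this Mannich-base alkylation the acidic acylphloroglucinol 16 protonates the amine of 14, loss of volatile Me2NH gives para-quinone methide 17, and the only free ring carbon of 16 adds to its exocyclic CH2 in a Michael-type manner with rearomatisation of both rings, O-alkylation being reversible and C-alkylation not.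

Compound list
1 | 2,6-dimethoxytoluene | Cc1c(OC)cccc1OC | starting material
2 | 1-bromo-2,4-dimethoxy-3-methylbenzene | COc1ccc(Br)c(OC)c1C | intermediate
3 | butyryl chloride | CCCC(Cl)=O | starting material
4 | N-methoxy-N-methylbutanamide | CCCC(=O)N(C)OC | intermediate
5 | methylmagnesium bromide | C[Mg]Br | starting material
6 | (2-bromo-3,5-dimethoxy-4-methylphenyl)lithium | [Li]c1cc(OC)c(C)c(OC)c1Br | intermediate (not isolated)
7 | (2-bromo-3,5-dimethoxy-4-methylphenyl)(methyl)magnesium | C[Mg]c1cc(OC)c(C)c(OC)c1Br | intermediate (not isolated)
8 | 1,2-didehydro-3,5-dimethoxy-4-methylbenzene (3,5-dimethoxy-4-methylbenzyne) | COC1=C(C)C(OC)=CC#C1 | intermediate (not isolated)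
9 | (2,4-dimethoxy-3,6-dimethylphenyl)magnesium bromide | Br[Mg]c1c(C)cc(OC)c(C)c1OC | intermediate (not isolated)
10 | bromomagnesium 1-(2,4-dimethoxy-3,6-dimethylphenyl)-1-[methoxy(methyl)amino]butan-1-olate (racemic) | CCCC(O[Mg]Br)(N(C)OC)c1c(C)cc(OC)c(C)c1OC | intermediate (not isolated)
11 | 1-(2,4-dimethoxy-3,6-dimethylphenyl)butan-1-one | CCCC(=O)c1c(C)cc(OC)c(C)c1OC | intermediate
12 | (2-butanoyl-5-methoxy-3,6-dimethylphenoxy)dichloroborane | CCCC(=O)c1c(C)cc(OC)c(C)c1OB(Cl)Cl | intermediate (not isolated)
13 | 1-(2-hydroxy-4-methoxy-3,6-dimethylphenyl)butan-1-one | CCCC(=O)c1c(C)cc(OC)c(C)c1O | intermediate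
14 | 1-{3-[(dimethylamino)methyl]-6-hydroxy-4-methoxy-2,5-dimethylphenyl}butan-1-one | CCCC(=O)c1c(C)c(CN(C)C)c(OC)c(C)c1O | intermediate
15 | 2,4,6-trihydroxytoluene (2-methylbenzene-1,3,5-triol) | Cc1c(O)cc(O)cc1O | starting material
16 | 1-(2,4,6-trihydroxy-3-methylphenyl)butan-1-one | CCCC(=O)c1c(O)cc(O)c(C)c1O | intermediate
17 | 2-butanoyl-5-methoxy-3,6-dimethyl-4-methylidenecyclohexa-2,5-dien-1-one | CCCC(=O)C1=C(C)C(=C)C(OC)=C(C)C1=O | intermediate (not isolated)
18 | 1-{3-[(3-butanoyl-2,4,6-trihydroxy-5-methylphenyl)methyl]-6-hydroxy-4-methoxy-2,5-dimethylphenyl}butan-1-one (CNP0189103.0) | CCCC(=O)c1c(C)c(Cc2c(O)c(C)c(O)c(C(=O)CCC)c2O)c(OC)c(C)c1O | target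

Total step count: 7
Longest linear sequence: 5 (steps 1, 3, 4, 5, 7)

Steps most likely to fail

**Step 3.**
- Possible failures:
  - The Grignard reagent captures the lithium amide before it metalates C2–H.
  - Bromine migrates between aryl anions.
  - The amide adds to the aryne.
  - The doubly ortho-substituted arylmagnesium is acylated only sluggishly.
- The fallback uses no aryne. It sets out from butyryl chloride 3 and comes back at ketone 11.
- Purchased 3,5-dimethoxytoluene F1 is lithiated between its two methoxyls (n-BuLi, THF, 0 °C to rt). Quenching with MeI gives 1,3-dimethoxy-2,5-dimethylbenzene F2.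
- Friedel–Crafts acylation of F2 with 3 (TiCl4, CH2Cl2, 0 °C) can occur only at one of two equivalent ring carbons. Each lies between a methoxyl and the C-methyl, so the reaction should deliver 11.

**Step 5.**
- Possible failures:
  - The iminium ion attacks the flanked C3 position too slowly.
  - Aminomethylation occurs at the carbon alpha to the ketone.
- The fallback avoids the amine altogether. It sets out from phenol 13 and comes back at target 18.
- Duff formylation (hexamethylenetetramine, CF3CO2H, reflux; aq. HCl) is the standard way to formylate para to a phenol whose ortho positions are blocked. It should give 3-butanoyl-4-hydroxy-6-methoxy-2,5-dimethylbenzaldehyde F3.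
- NaBH4 (MeOH, 0 °C) should reduce only the aldehyde, because the ketone is flanked on both sides and tied up as a chelated phenoxide. This gives 1-[6-hydroxy-3-(hydroxymethyl)-4-methoxy-2,5-dimethylphenyl]butan-1-one F4.
- ZnCl2 in 1,4-dioxane (rt to 60 °C) ionises the benzylic alcohol. The free ring carbon of 16 is then benzylated in a Friedel–Crafts manner to give 18.

**Step 7.**
- Possible failures:
  - The neutral amine is expelled too slowly at reflux.
  - The CH2 unit transfers to ring B by retro-Mannich cleavage, which leads to symmetrical coupling.
  - The aryl groups on the bridge exchange on long heating.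
- The fallback replaces thermal extrusion by an isolated, charged electrophile that fragments at room temperature. It sets out from Mannich base 14 and comes back at target 18.
- N-Methylation of 14 with MeI (acetone, rt, no base, so the phenol is not touched) gives the salt 1-(3-butanoyl-4-hydroxy-6-methoxy-2,5-dimethylphenyl)-N,N,N-trimethylmethanaminium iodide F5. It is filtered free of MeI.
- F5 is stirred with 16 and NaHCO3 in aqueous MeCN at rt. Trimethylamine leaves, and the quinone methide is taken up by the phloroglucinolate carbon under conditions too mild for bridge scrambling.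

Further compounds
F1 | step 3 | 3,5-dimethoxytoluene (purchased) | COc1cc(C)cc(OC)c1
F2 | step 3 | 1,3-dimethoxy-2,5-dimethylbenzene | COc1cc(C)cc(OC)c1C
F3 | step 5 | 3-butanoyl-4-hydroxy-6-methoxy-2,5-dimethylbenzaldehyde | CCCC(=O)c1c(C)c(C=O)c(OC)c(C)c1O
F4 | step 5 | 1-[6-hydroxy-3-(hydroxymethyl)-4-methoxy-2,5-dimethylphenyl]butan-1-one | CCCC(=O)c1c(C)c(CO)c(OC)c(C)c1O
F5 | step 7 | 1-(3-butanoyl-4-hydroxy-6-methoxy-2,5-dimethylphenyl)-N,N,N-trimethylmethanaminium iodide | CCCC(=O)c1c(C)c(C[N+](C)(C)C)c(OC)c(C)c1O.[I-]
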